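Ring A is a benzene ring with vicinal oxygens at C6 and C7, fused to ring B through C4a and C8a, and the route rests on taking it apart into three alkynes. A cobalt-catalysed [2+2+2] cocyclisation of an enantiopure 1,7-diyne with bis(pinacolboryl)acetylene forms C4a–C8a, C5–C6 and C7–C8 in one operation, closes rings A and B together and leaves boron where the catechol oxygens belong. The diyne carries C1 and C2 preset, an (E)-C3=C4 alkene that holds both alkynes on one side, a tris(benzyloxy)phenyl group as latent pyranone, and tert-butyl rather than methyl esters, so that no base or hot aqueous acid is needed once the pyranone exists.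

Key step: step 8

Remark: the target is read as the (1R,2S), 1,2-trans acid; 1, 2, 4, 8, 10 and 15 are taken as catalogue compounds; the bisphosphine antipode in step 2 is the one that delivers (R)-5, to be confirmed on the first run; the descriptor changes at C1 (R, S in 14, then R) and C2 (R in 9, then S) reflect CIP priorities only, not a change in space.

Step 1
Reactants: 1 3,4,5-tris(benzyloxy)benzaldehyde; 2 Meldrum's acid (2,2-dimethyl-1,3-dioxane-4,6-dione)
Product: 3 5-[3,4,5-tris(benzyloxy)benzylidene]-2,2-dimethyl-1,3-dioxane-4,6-dione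
Conditions: pyrrolidinium acetate (10 mol%), toluene, rt
Reagents that add atoms: none
Why: Knoevenagel condensation of an aromatic aldehyde with the strongly C–H acidic cyclic malonate gives a doubly activated acceptor that is symmetric at the malonate carbon, so no alkene geometry has to be controlled.

Step 2
Reactants: 3 arylidene Meldrum's acid; 4 trimethylsilylacetylene
Product: 5 5-{(1R)-1-[3,4,5-tris(benzyloxy)phenyl]-3-(trimethylsilyl)prop-2-yn-1-yl}-2,2-dimethyl-1,3-dioxane-4,6-dione
Conditions: Rh(acac)(C2H4)2 (5 mol%), 3,5-Xyl-MeO-BIPHEP (6 mol%, antipode that gives (R)-5), 4 (3 equiv), 1,4-dioxane, rt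
Reagents that add atoms: none
Why: Rhodium-catalysed asymmetric conjugate alkynylation, in which a monovalent rhodium acetylide adds 1,4 to the alkylidene Meldrum's acid and the chiral bisphosphine selects the enantioface, sets C1 as the only new stereocentre, while the bulky silyl group suppresses alkyne oligomerisation.

Step 3
Reactants: 5 Meldrum's acid adduct
Product: 7 tert-butyl (3R)-3-[3,4,5-tris(benzyloxy)phenyl]-5-(trimethylsilyl)pent-4-ynoate, via malonic half ester 6 (not isolated)
Conditions: t-BuOH, toluene, 90 °C; then pyridine, 110 °C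
Reagents that add atoms: tert-butanol, CC(C)(C)O
Why: Alcoholysis of the cyclic acylal opens the dioxanedione with loss of acetone to the mono-tert-butyl malonate, which decarboxylates on heating in pyridine (Meldrum's acid alcoholysis and decarboxylation), the hindered alcohol sparing the C–Si bond and C1 not being enolisable.

Step 4
Reactants: 7 tert-butyl pentynoate; 8 tert-butyl bromoacetate
Product: 9 di-tert-butyl (2R)-2-{(1R)-1-[3,4,5-tris(benzyloxy)phenyl]-3-(trimethylsilyl)prop-2-yn-1-yl}butanedioate
Conditions: LiN(iPr)2 (1.1 equiv), THF, −78 °C; then 8 (1.3 equiv), DMPU, −78 → −40 °C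
Reagents that add atoms: none
Why: SN2 alkylation of the lithium ester enolate, in which A(1,3) strain holds the C1–H bond in the enolate plane and the electrophile approaches anti to the aryl group past the slim alkynyl group, should set C2 in the relative configuration that becomes 1,2-trans in ring B, any minor epimer being removed by chromatography.

Step 5
Reactants: 9 succinate; 10 3-(trimethylsilyl)prop-2-ynal
Product: 11 di-tert-butyl (2S)-2-{(1R)-1-[3,4,5-tris(benzyloxy)phenyl]-3-(trimethylsilyl)prop-2-yn-1-yl}-3-[1-hydroxy-3-(trimethylsilyl)prop-2-yn-1-yl]butanedioate (mixture at C3 and the carbinol carbon)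
Conditions: LiN(iPr)2 (1.05 equiv), THF, −78 °C; then 10 (1.2 equiv), −78 °C; AcOH, −78 °C
Reagents that add atoms: none
Why: Aldol addition of the kinetic enolate, formed at the unhindered C3 methylene and not at the shielded C2 methine, to the very electrophilic ynal at low temperature leaves C1 and C2 untouched, and the two new centres are erased in step 6.

Step 6
Reactants: 11 aldol adduct
Product: 13 di-tert-butyl (2S,3E)-2-{(1R)-1-[3,4,5-tris(benzyloxy)phenyl]-3-(trimethylsilyl)prop-2-yn-1-yl}-3-[3-(trimethylsilyl)prop-2-yn-1-ylidene]butanedioate, via mesylate 12 (not isolated)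
Conditions: MsCl, Et3N, CH2Cl2, −20 → 0 °C; then DBU (1.5 equiv), 0 °C → rt
Reagents that add atoms: none
Why: Mesylation followed by E1cB elimination through the C3 ester enolate is stereoconvergent and should give the (E)-alkylidene succinate, the alkynyl group settling trans to the C3 ester and therefore cis to C2, while the hindered tertiary C2–H is removed far more slowly than the β-mesyloxy ester eliminates.

Step 7
Reactants: 13 bis-silyl enyne
Product: 14 di-tert-butyl (2S,3E)-2-{(1S)-1-[3,4,5-tris(benzyloxy)phenyl]prop-2-yn-1-yl}-3-(prop-2-yn-1-ylidene)butanedioate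
Conditions: Bu4NF/AcOH (1:1, 2.5 equiv), THF, 0 °C
Reagents that add atoms: none
Why: Fluoride-induced protodesilylation of both alkynylsilanes under acetic acid buffering keeps the medium non-basic, so that neither the doubly activated C2–H nor the propargylic and benzylic C1–H is exchanged and the skipped enyne does not isomerise to an allene.

Step 8
Reactants: 14 1,7-diyne; 15 bis(pinacolboryl)acetylene
Product: 16 di-tert-butyl (1R,2S)-6,7-bis(4,4,5,5-tetramethyl-1,3,2-dioxaborolan-2-yl)-1-[3,4,5-tris(benzyloxy)phenyl]-1,2-dihydronaphthalene-2,3-dicarboxylate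
Conditions: (C5H5)Co(CO)2 (20 mol%), 15 (3 equiv), toluene, reflux, hν (visible), 14 added by syringe pump over several hours, Ar
Reagents that add atoms: none
Why: Heat and light strip CO from (C5H5)Co(CO)2, the monovalent cobalt fragment binds the two alkynes of 14 and couples them oxidatively (C4a–C8a) to a cobaltacyclopentadiene annulated to ring B, and this takes up 15, inserts it (C5–C6 and C7–C8) and releases the arene by reductive elimination. The closest known reaction type is the cobalt-catalysed cocyclisation of α,ω-diynes with silyl- or boryl-substituted alkynes, alkynylboronates included, to fused arenes. Ring B closes in the intramolecular oxidative coupling across the four-atom tether C1–C2–C3=C4, exo at both alkynes, and ring A closes in the intermolecular [2+2+2] event by insertion of the third alkyne into the metallacycle and reductive elimination. No stereocentre is created, C1 and C2 are spectators under neutral aprotic conditions, and the one geometric demand, an (E)-alkene that places the enyne alkyne cis to C2, is met in step 6. The step needs cross-cyclisation to win over diyne self-coupling, which the tether, the slow addition of 14 into an excess of 15 and the bulk of 15 (no self-trimerisation) should secure, and the symmetry of 15 removes any regiochemical question and puts boron exactly at C6 and C7.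

Step 9
Reactants: 16 bis-boronate
Product: 18 di-tert-butyl (1R,2S)-6,7-diacetoxy-1-[3,4,5-tris(benzyloxy)phenyl]-1,2-dihydronaphthalene-2,3-dicarboxylate, via catechol 17 (not isolated)
Conditions: NaBO3·4H2O (6 equiv), THF/H2O, rt, Ar; work-up at pH 4; then Ac2O, pyridine, DMAP (cat.), CH2Cl2, 0 °C → rt
Reagents that add atoms: sodium perborate, [Na+].[O-]OB=O; acetic anhydride, CC(=O)OC(C)=O
Why: Perborate oxidation of both aryl C–B bonds (1,2-shift of the aryl group from boron to oxygen) gives the catechol, which is acetylated at once because it is air-sensitive and because the diacetate deactivates ring A towards the peracid of step 11, the electron-poor hindered acrylate and the tert-butyl esters being inert to this mild oxidant.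

Step 10
Reactants: 18 diacetate
Product: 19 (1R,2S)-6,7-diacetoxy-1-(3,4,5-trihydroxyphenyl)-1,2-dihydronaphthalene-2,3-dicarboxylic acid
Conditions: BCl3 (8 equiv), C6HMe5 (10 equiv), CH2Cl2, −78 → −20 °C; then H2O/THF
Reagents that add atoms: none
Why: Lewis-acid dealkylation in which BCl3 ionises the three aryl benzyl ethers and the two tert-butyl esters (more labile than benzyl esters, which this reagent is known to cleave), while pentamethylbenzene traps the benzyl cations and prevents C-benzylation of the pyrogallol, and aryl acetates and the electron-poor alkene do not react at this temperature.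

Step 11
Reactants: 19 pyrogallol diacid
Product: 23 (1R,2S)-6,7-diacetoxy-1-(6-carboxy-2-oxo-2H-pyran-4-yl)-1,2-dihydronaphthalene-2,3-dicarboxylic acid, via hydroxy-o-quinone 20 (not isolated), via muconic anhydride 21 (not isolated), via hydroxymuconic acid 22 (not isolated)
Conditions: CH3CO3H (2.5 equiv), NaOAc (cat.), AcOH, 15 °C → rt
Reagents that add atoms: peracetic acid, CC(=O)OO
Why: Peracid ring fission of a pyrogallol, in which the free triol (the only electron-rich ring left) is oxidised to the hydroxy-o-quinone, a Baeyer–Villiger-type oxygen insertion into the dione C–C bond gives the anhydride, ring opening gives the 2-hydroxy-cis,cis-muconic acid and its enol hydroxyl lactonises onto the cis-disposed distal carboxyl to the 2-pyranone-6-carboxylic acid, the local symmetry of the pyrogallol making both fission sites equivalent.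

Step 12
Reactants: 23 pyranone triacid diacetate
Product: 24 (1R,2S)-1-(6-carboxy-2-oxo-2H-pyran-4-yl)-6,7-dihydroxy-1,2-dihydronaphthalene-2,3-dicarboxylic acid (target)
Conditions: 2 M HCl, THF/H2O, 45 °C, Ar
Reagents that add atoms: none
Why: Acid-catalysed hydrolysis of the two aryl acetates runs under conditions in which the pyranone lactone, the carboxylic acids and the free catechol are stable and no base touches the pyranone, and the 1,2-trans arrangement, being the more stable one, is not at risk.

Compound list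
1 | 3,4,5-tris(benzyloxy)benzaldehyde | O=Cc1cc(OCc2ccccc2)c(OCc2ccccc2)c(OCc2ccccc2)c1 | starting material
2 | Meldrum's acid (2,2-dimethyl-1,3-dioxane-4,6-dione) | CC1(C)OC(=O)CC(=O)O1 | starting material
3 | 5-[3,4,5-tris(benzyloxy)benzylidene]-2,2-dimethyl-1,3-dioxane-4,6-dione | CC1(C)OC(=O)C(=Cc2cc(OCc3ccccc3)c(OCc3ccccc3)c(OCc3ccccc3)c2)C(=O)O1 | intermediate
4 | trimethylsilylacetylene | C#C[Si](C)(C)C | starting material
5 | 5-{(1R)-1-[3,4,5-tris(benzyloxy)phenyl]-3-(trimethylsilyl)prop-2-yn-1-yl}-2,2-dimethyl-1,3-dioxane-4,6-dione | CC1(C)OC(=O)C(C(=O)O1)[C@@H](C#C[Si](C)(C)C)c1cc(OCc2ccccc2)c(OCc2ccccc2)c(OCc2ccccc2)c1 | intermediate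
6 | 3-tert-butoxy-3-oxo-2-{(1R)-1-[3,4,5-tris(benzyloxy)phenyl]-3-(trimethylsilyl)prop-2-yn-1-yl}propanoic acid (not isolated; malonate carbon unassigned) | CC(C)(C)OC(=O)C(C(=O)O)[C@@H](C#C[Si](C)(C)C)c1cc(OCc2ccccc2)c(OCc2ccccc2)c(OCc2ccccc2)c1 | intermediate
7 | tert-butyl (3R)-3-[3,4,5-tris(benzyloxy)phenyl]-5-(trimethylsilyl)pent-4-ynoate | CC(C)(C)OC(=O)C[C@@H](C#C[Si](C)(C)C)c1cc(OCc2ccccc2)c(OCc2ccccc2)c(OCc2ccccc2)c1 | intermediate
8 | tert-butyl bromoacetate | CC(C)(C)OC(=O)CBr | starting material
9 | di-tert-butyl (2R)-2-{(1R)-1-[3,4,5-tris(benzyloxy)phenyl]-3-(trimethylsilyl)prop-2-yn-1-yl}butanedioate | CC(C)(C)OC(=O)C[C@@H](C(=O)OC(C)(C)C)[C@@H](C#C[Si](C)(C)C)c1cc(OCc2ccccc2)c(OCc2ccccc2)c(OCc2ccccc2)c1 | intermediate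
10 | 3-(trimethylsilyl)prop-2-ynal | O=CC#C[Si](C)(C)C | starting material
11 | di-tert-butyl (2S)-2-{(1R)-1-[3,4,5-tris(benzyloxy)phenyl]-3-(trimethylsilyl)prop-2-yn-1-yl}-3-[1-hydroxy-3-(trimethylsilyl)prop-2-yn-1-yl]butanedioate (mixture at C3 and the carbinol carbon) | C[Si](C)(C)C#CC(O)C(C(=O)OC(C)(C)C)[C@@H](C(=O)OC(C)(C)C)[C@@H](C#C[Si](C)(C)C)c1cc(OCc2ccccc2)c(OCc2ccccc2)c(OCc2ccccc2)c1 | intermediate
12 | di-tert-butyl (2S)-2-{(1R)-1-[3,4,5-tris(benzyloxy)phenyl]-3-(trimethylsilyl)prop-2-yn-1-yl}-3-[1-(methanesulfonyloxy)-3-(trimethylsilyl)prop-2-yn-1-yl]butanedioate (not isolated) | C[Si](C)(C)C#CC(OS(C)(=O)=O)C(C(=O)OC(C)(C)C)[C@@H](C(=O)OC(C)(C)C)[C@@H](C#C[Si](C)(C)C)c1cc(OCc2ccccc2)c(OCc2ccccc2)c(OCc2ccccc2)c1 | intermediate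
13 | di-tert-butyl (2S,3E)-2-{(1R)-1-[3,4,5-tris(benzyloxy)phenyl]-3-(trimethylsilyl)prop-2-yn-1-yl}-3-[3-(trimethylsilyl)prop-2-yn-1-ylidene]butanedioate | C[Si](C)(C)C#C/C=C(/C(=O)OC(C)(C)C)[C@@H](C(=O)OC(C)(C)C)[C@@H](C#C[Si](C)(C)C)c1cc(OCc2ccccc2)c(OCc2ccccc2)c(OCc2ccccc2)c1 | intermediate
14 | di-tert-butyl (2S,3E)-2-{(1S)-1-[3,4,5-tris(benzyloxy)phenyl]prop-2-yn-1-yl}-3-(prop-2-yn-1-ylidene)butanedioate | C#C/C=C(/C(=O)OC(C)(C)C)[C@@H](C(=O)OC(C)(C)C)[C@@H](C#C)c1cc(OCc2ccccc2)c(OCc2ccccc2)c(OCc2ccccc2)c1 | intermediate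
15 | bis(pinacolboryl)acetylene | CC1(C)OB(C#CB2OC(C)(C)C(C)(C)O2)OC1(C)C | starting material
16 | di-tert-butyl (1R,2S)-6,7-bis(4,4,5,5-tetramethyl-1,3,2-dioxaborolan-2-yl)-1-[3,4,5-tris(benzyloxy)phenyl]-1,2-dihydronaphthalene-2,3-dicarboxylate | CC(C)(C)OC(=O)C1=Cc2cc(B3OC(C)(C)C(C)(C)O3)c(B3OC(C)(C)C(C)(C)O3)cc2[C@@H](c2cc(OCc3ccccc3)c(OCc3ccccc3)c(OCc3ccccc3)c2)[C@@H]1C(=O)OC(C)(C)C | intermediate
17 | di-tert-butyl (1R,2S)-6,7-dihydroxy-1-[3,4,5-tris(benzyloxy)phenyl]-1,2-dihydronaphthalene-2,3-dicarboxylate (not isolated) | CC(C)(C)OC(=O)C1=Cc2cc(O)c(O)cc2[C@@H](c2cc(OCc3ccccc3)c(OCc3ccccc3)c(OCc3ccccc3)c2)[C@@H]1C(=O)OC(C)(C)C | intermediate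
18 | di-tert-butyl (1R,2S)-6,7-diacetoxy-1-[3,4,5-tris(benzyloxy)phenyl]-1,2-dihydronaphthalene-2,3-dicarboxylate | CC(C)(C)OC(=O)C1=Cc2cc(OC(C)=O)c(OC(C)=O)cc2[C@@H](c2cc(OCc3ccccc3)c(OCc3ccccc3)c(OCc3ccccc3)c2)[C@@H]1C(=O)OC(C)(C)C | intermediate
19 | (1R,2S)-6,7-diacetoxy-1-(3,4,5-trihydroxyphenyl)-1,2-dihydronaphthalene-2,3-dicarboxylic acid | O=C(O)C1=Cc2cc(OC(C)=O)c(OC(C)=O)cc2[C@@H](c2cc(O)c(O)c(O)c2)[C@@H]1C(=O)O | intermediate
20 | (1R,2S)-6,7-diacetoxy-1-(5-hydroxy-3,4-dioxocyclohexa-1,5-dien-1-yl)-1,2-dihydronaphthalene-2,3-dicarboxylic acid (not isolated) | O=C(O)C1=Cc2cc(OC(C)=O)c(OC(C)=O)cc2[C@@H](C2=CC(=O)C(=O)C(O)=C2)[C@@H]1C(=O)O | intermediate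
21 | (1R,2S)-6,7-diacetoxy-1-(6-hydroxy-2,7-dioxo-2,7-dihydrooxepin-4-yl)-1,2-dihydronaphthalene-2,3-dicarboxylic acid (not isolated) | O=C(O)C1=Cc2cc(OC(C)=O)c(OC(C)=O)cc2[C@@H](C2=CC(=O)OC(=O)C(O)=C2)[C@@H]1C(=O)O | intermediate
22 | (2E,4Z)-4-[(1R,2S)-6,7-diacetoxy-2,3-dicarboxy-1,2-dihydronaphthalen-1-yl]-2-hydroxyhexa-2,4-dienedioic acid (not isolated) | O=C(O)C1=Cc2cc(OC(C)=O)c(OC(C)=O)cc2[C@@H](/C(=C/C(=O)O)/C=C(/O)C(=O)O)[C@@H]1C(=O)O | intermediate
23 | (1R,2S)-6,7-diacetoxy-1-(6-carboxy-2-oxo-2H-pyran-4-yl)-1,2-dihydronaphthalene-2,3-dicarboxylic acid | O=C(O)C1=Cc2cc(OC(C)=O)c(OC(C)=O)cc2[C@@H](c2cc(C(=O)O)oc(=O)c2)[C@@H]1C(=O)O | intermediate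
24 | (1R,2S)-1-(6-carboxy-2-oxo-2H-pyran-4-yl)-6,7-dihydroxy-1,2-dihydronaphthalene-2,3-dicarboxylic acid | O=C(O)C1=Cc2cc(O)c(O)cc2[C@@H](c2cc(C(=O)O)oc(=O)c2)[C@@H]1C(=O)O | target

Total step count: 12. Longest linear sequence: 12 steps, from 1 to 24.

Steps most likely to fail

Step 8. The diyne may be consumed by self-oligomerisation on cobalt because the hindered diboryl alkyne enters the cobaltacycle too slowly, or the catalyst may be held back as a stable cyclopentadienylcobalt complex of the product. The fallback sets out from 14 and 15 and prebinds the alkyne to the metal, so that cross-selection no longer depends on concentration. Treating 15 with Co2(CO)8 (zerovalent cobalt, pentane or THF, rt, loss of CO) gives hexacarbonyl[μ-bis(pinacolboryl)acetylene]dicobalt F1. Heating F1 with slowly added 14 in refluxing toluene or xylene is the known thermal cycloaddition of alkyne–hexacarbonyldicobalt complexes of alkynylboronates with α,ω-diynes. After removal of cobalt with air and dilute HCl the route is rejoined at 16.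

Step 11. Excess peracid may attack the quinone or muconate stage before lactonisation is complete, or a ring A phenol laid bare by acetyl loss, so that ring fission becomes unselective. The fallback sets out from 19 and separates the two redox events. One equivalent of o-chloranil (THF, −20 °C) dehydrogenates the pyrogallol to 20 as a defined intermediate. One equivalent of mCPBA (CH2Cl2/THF, 0 °C) then effects the Baeyer–Villiger insertion to 21, which on warming in aqueous AcOH passes through 22 and lactonises. The route is rejoined at 23; no compound outside the list is made (F0).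

Step 6. The elimination may lose geometric control and give the (Z)-enyne, which cannot cyclise, or the base may epimerise C2. The fallback sets out from 9 and builds the alkene with its geometry fixed before the alkyne is attached. Claisen formylation of the C3 enolate (LiN(iPr)2, then 2,2,2-trifluoroethyl formate, THF, −78 °C) gives di-tert-butyl (2S)-3-formyl-2-{(1R)-1-[3,4,5-tris(benzyloxy)phenyl]-3-(trimethylsilyl)prop-2-yn-1-yl}butanedioate F2. Triflation of its enolate under non-chelating conditions (Tf2O, aqueous Me4NOH, toluene, 0 °C) should give the (E)-enol triflate F3, with the triflate trans to the ester. Sonogashira coupling of F3 with 4 (Pd(PPh3)2Cl2, CuI, Et3N, THF, rt) proceeds with retention of alkene geometry and rejoins the route at 13.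

Further compounds
F1 | step 8 | hexacarbonyl[μ-bis(pinacolboryl)acetylene]dicobalt | CC1(C)OB(C#CB2OC(C)(C)C(C)(C)O2)OC1(C)C.[Co].[Co].[C-]#[O+].[C-]#[O+].[C-]#[O+].[C-]#[O+].[C-]#[O+].[C-]#[O+]
F0 | step 11 | none | none
F2 | step 6 | di-tert-butyl (2S)-3-formyl-2-{(1R)-1-[3,4,5-tris(benzyloxy)phenyl]-3-(trimethylsilyl)prop-2-yn-1-yl}butanedioate (C3 unassigned, enolised) | O=CC(C(=O)OC(C)(C)C)[C@@H](C(=O)OC(C)(C)C)[C@@H](C#C[Si](C)(C)C)c1cc(OCc2ccccc2)c(OCc2ccccc2)c(OCc2ccccc2)c1
F3 | step 6 | di-tert-butyl (2S,3E)-2-{(1R)-1-[3,4,5-tris(benzyloxy)phenyl]-3-(trimethylsilyl)prop-2-yn-1-yl}-3-{[(trifluoromethanesulfonyl)oxy]methylidene}butanedioate | FC(F)(F)S(=O)(=O)O/C=C(/C(=O)OC(C)(C)C)[C@@H](C(=O)OC(C)(C)C)[C@@H](C#C[Si](C)(C)C)c1cc(OCc2ccccc2)c(OCc2ccccc2)c(OCc2ccccc2)c1
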